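**Retrosynthetic overview**
1. Feature: ring C has oxygen on C1, C2, C4 and C6 and hydrogen on C3 and C5. C2–C1–C6 is therefore 1,3-dimethoxyacetone, and C3–C4–C5 is a malonaldehyde whose C4 oxygen is O1 of ring D, the oxygen lying between the aryloxy groups at D2 and D6.
2. Key disconnection: bonds C2–C3 and C5–C6 of ring C ([3+3] benzannulation). The crowded D–O–C ether is made beforehand as an alkyl ether, by SN2 with bromoacetaldehyde diethyl acetal followed by a one-carbon aminomethylenation.
3. Ring D phenol: double SNAr of the E–F biaryl phenol on 2,6-difluoro-4-methoxybenzaldehyde, then CHO to OH (Baeyer–Villiger). The E–F and B–B' biaryl bonds come from Suzuki–Miyaura couplings.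
4. After ring C: its free C1–OH displaces fluoride from the B–B' fluoroaldehyde (SNAr), CHO is again turned into OH, an Ullmann coupling brings ring A, and BBr3 frees all 22 hydroxyls.
5. Ring order: only ring C is built de novo. The bought arenes are joined in the order F–E, D, (C), B–B', A. There is no stereocentre and no stereogenic axis, because rings F and B' are symmetric about their biaryl bonds.

Key step: step 9

Remark: ArEF stands for 2,4,6-trimethoxy-3-(2,4,6-trimethoxyphenyl)phenyl (ring E bearing ring F).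
Assumption: 16 is written as the dialdehyde tautomer although it should exist as the enol, and the push–pull alkenes 15, 18, 19 and 20 are configurationally labile and are written in one expected geometry only.

Step 1
Reactants: 1 2,4,6-trimethoxybenzaldehyde
Product: 2 3-bromo-2,4,6-trimethoxybenzaldehyde
Conditions: NBS (1.0 equiv), MeCN, 0 °C → rt
Reagents that add atoms: N-bromosuccinimide, O=C1CCC(=O)N1Br
Why: Electrophilic aromatic bromination, in which C3 (equivalent to C5) is the only free position type and is activated by three methoxy groups, while bromine and the formyl group deactivate the ring enough for one equivalent of NBS to stop at the monobromide.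

Step 2
Reactants: 2 3-bromo-2,4,6-trimethoxybenzaldehyde; 3 2,4,6-trimethoxyphenylboronic acid
Product: 4 2,4,6-trimethoxy-3-(2,4,6-trimethoxyphenyl)benzaldehyde
Conditions: 3 (1.8 equiv), Pd(OAc)2 (5 mol %), SPhos (10 mol %), K3PO4, toluene, 100 °C, argon
Reagents that add atoms: none
Why: Suzuki–Miyaura coupling, for which the bulky electron-rich ligand SPhos is known to carry zerovalent palladium through oxidative addition and reductive elimination of tetra-ortho-substituted biaryls, with the excess of 3 offsetting protodeboronation.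

Step 3
Reactants: 4 2,4,6-trimethoxy-3-(2,4,6-trimethoxyphenyl)benzaldehyde
Product: 6 2,4,6-trimethoxy-3-(2,4,6-trimethoxyphenyl)phenol (ArEF–OH), via aryl formate 5 (not isolated)
Conditions: mCPBA, CH2Cl2, 0 °C → rt; then K2CO3 (cat.), MeOH, rt, argon
Reagents that add atoms: 3-chloroperbenzoic acid (mCPBA), OOC(=O)c1cccc(Cl)c1
Why: Baeyer–Villiger oxidation of an electron-rich benzaldehyde, in which the ortho and para methoxy groups make aryl migration in the Criegee adduct faster than hydride migration, followed by base-catalysed methanolysis of the formate (the two-stage equivalent of a Dakin oxidation).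

Step 4
Reactants: 6 ArEF–OH (2.1 equiv); 7 2,6-difluoro-4-methoxybenzaldehyde
Product: 9 4-methoxy-2,6-bis(ArEF-oxy)benzaldehyde, via monoether 8 (not isolated)
Conditions: K2CO3, DMSO, 120 °C, argon
Reagents that add atoms: none
Why: Twofold nucleophilic aromatic substitution (SNAr, addition–elimination), in which each fluorine is ortho to the formyl group that stabilises the Meisenheimer adduct, the 4-methoxy group is meta to both reacting carbons, and the small fluoride leaving group tolerates a di-ortho-methoxy phenoxide.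

Step 5
Reactants: 9 4-methoxy-2,6-bis(ArEF-oxy)benzaldehyde
Product: 11 4-methoxy-2,6-bis(ArEF-oxy)phenol (ring D phenol), via aryl formate 10 (not isolated)
Conditions: mCPBA, CH2Cl2, 0 °C → rt; then K2CO3 (cat.), MeOH, rt, argon
Reagents that add atoms: 3-chloroperbenzoic acid (mCPBA), OOC(=O)c1cccc(Cl)c1
Why: Baeyer–Villiger oxidation and formate methanolysis as in step 3, the 2,4,6-trioxygenated ring D being an excellent migrating group and the phenol being released only after the peracid has been removed.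

Step 6
Reactants: 11 4-methoxy-2,6-bis(ArEF-oxy)phenol; 12 bromoacetaldehyde diethyl acetal
Product: 13 2-(2,2-diethoxyethoxy)-5-methoxy-1,3-bis(ArEF-oxy)benzene
Conditions: 12 (3 equiv), K2CO3, DMF, 110 °C, argon
Reagents that add atoms: none
Why: Williamson ether synthesis (SN2), in which the phenoxide oxygen, although flanked by two aryloxy groups, only has to reach an unbranched primary carbon, so the most hindered C–O bond of the target is made at the sp3 stage.

Step 7
Reactants: 13 2-(2,2-diethoxyethoxy)-5-methoxy-1,3-bis(ArEF-oxy)benzene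
Product: 14 2-[4-methoxy-2,6-bis(ArEF-oxy)phenoxy]acetaldehyde
Conditions: 2 M HCl, THF, 50 °C
Reagents that add atoms: water, O
Why: Acid-catalysed acetal hydrolysis, to which aryl methyl and diaryl ethers are inert, in which both ortho positions of ring D are blocked so no benzofuran can form, and in which dilute water-rich acid is too weak to drive Friedel–Crafts attack by rings F on the aldehyde.

Step 8
Reactants: 14 2-[4-methoxy-2,6-bis(ArEF-oxy)phenoxy]acetaldehyde
Product: 16 2-[4-methoxy-2,6-bis(ArEF-oxy)phenoxy]malonaldehyde, via enaminal 15 (not isolated)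
Conditions: t-BuOCH(NMe2)2, toluene, 70 °C; evaporate; 1 M NaOH, EtOH, 60 °C; 1 M HCl to pH 4, 0 °C
Reagents that add atoms: tert-butoxybis(dimethylamino)methane, CN(C)C(OC(C)(C)C)N(C)C; sodium hydroxide, [Na+].[OH-]
Why: Aminomethylenation of a CH-acidic aldehyde with an aminal ester, which is non-acidic and so spares the electron-rich rings that a Vilsmeier reagent would formylate, followed by the standard alkaline hydrolysis of a 3-(dimethylamino)acrolein to the malonaldehyde, whose acidity allows purification by base extraction.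

Step 9
Reactants: 16 2-[4-methoxy-2,6-bis(ArEF-oxy)phenoxy]malonaldehyde; 17 1,3-dimethoxypropan-2-one
Product: 21 4-[4-methoxy-2,6-bis(ArEF-oxy)phenoxy]-2,6-dimethoxyphenol (ring C phenol), via vinamidinium chloride 18 (not isolated), via potassium enolate 19 (not isolated), via dienaminone 20 (not isolated)
Conditions: 16, PhNHMe (1 equiv), PhNHMe·HCl (1 equiv), 4 Å MS, EtOH, rt, evaporate, toluene azeotrope; separately 17 (1.1 equiv), KOtBu (1.1 equiv), THF, −20 °C; combine, −20 °C → rt; KOtBu (2 equiv), 60 °C; aq NH4Cl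
Reagents that add atoms: none
Why: Proposed new method: under base the free dialdehyde 16 would rest as an unreactive vinylogous carboxylate, so it is first capped with N-methylaniline as the cationic vinamidinium 18, whose termini are C3 and C5 and whose central carbon is C4 of ring C. Enolate 19 adds through a methoxy-bearing carbon to one terminus and N-methylaniline leaves (addition–elimination, bond C2–C3) to give the push–pull dienaminone 20, further KOtBu enolises the remaining CH2OMe, and the 1-oxidohexatriene so formed makes bond C5–C6. Ring C closes by a thermal disrotatory 6π electrocyclisation, in polar terms a favoured 6-(enolendo)-exo-trig attack of C6 on the C5=N terminus, and vinylogous E1cB loss of the second N-methylaniline (a far better nucleofuge than dimethylamide in aprotic base) followed by tautomerisation gives the phenolate irreversibly. The closest known reaction types are the condensation of sodium nitromalonaldehyde with dialkyl or dibenzyl ketones to 2,6-disubstituted 4-nitrophenols and the annulation of ketone enolates with 2-substituted vinamidinium salts; a donor-substituted 2-aryloxy three-carbon unit paired with an α,α'-dialkoxy ketone has not been shown. No stereocentre is formed, and because both partners are symmetric either orientation leads to the same arene. The step needs cross-condensation to beat self-aldolisation of 17 and a one-to-one union to beat a two-to-one union: cation 18 is much more electrophilic than ketone 17 or dienaminone 20, self-aldol addition is reversible, only about one equivalent of 19 is offered, and aromatisation is the sole irreversible exit.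

Step 10
Reactants: 22 1-fluoro-3,5-dimethoxybenzene
Product: 24 4-fluoro-2,6-dimethoxybenzaldehyde, via aryllithium 23 (not isolated)
Conditions: n-BuLi, Et2O, −20 → 0 °C; DMF, −78 °C → rt; 1 M HCl
Reagents that add atoms: N,N-dimethylformamide, CN(C)C=O
Why: Directed ortho-metalation and formylation, in which n-BuLi alone in diethyl ether acts under coordination control and should lithiate the carbon between the two methoxy groups (para to fluorine) rather than the fluorine-adjacent carbons favoured by acidity-controlled superbases, any regioisomeric aldehyde being removable at this cheap stage.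

Step 11
Reactants: 24 4-fluoro-2,6-dimethoxybenzaldehyde
Product: 25 3-bromo-4-fluoro-2,6-dimethoxybenzaldehyde
Conditions: NBS (1.0 equiv), MeCN, rt
Reagents that add atoms: N-bromosuccinimide, O=C1CCC(=O)N1Br
Why: Electrophilic aromatic bromination at C3 (equivalent to C5), which is ortho to one methoxy group, para to the other and meta to the formyl group, so only one monobromide can form.

Step 12
Reactants: 25 3-bromo-4-fluoro-2,6-dimethoxybenzaldehyde; 3 2,4,6-trimethoxyphenylboronic acid
Product: 26 4-fluoro-2,6-dimethoxy-3-(2,4,6-trimethoxyphenyl)benzaldehyde (ring B–B' fluoroaldehyde)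
Conditions: 3 (1.8 equiv), Pd(OAc)2 (5 mol %), SPhos (10 mol %), K3PO4, toluene, 100 °C, argon
Reagents that add atoms: none
Why: Suzuki–Miyaura coupling as in step 2, made easier by the small fluorine as one of the four ortho substituents, with the C–F bond inert to zerovalent palladium and the non-polar medium suppressing displacement of the activated fluoride.

Step 13
Reactants: 21 4-[4-methoxy-2,6-bis(ArEF-oxy)phenoxy]-2,6-dimethoxyphenol; 26 4-fluoro-2,6-dimethoxy-3-(2,4,6-trimethoxyphenyl)benzaldehyde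
Product: 27 4-{4-[4-methoxy-2,6-bis(ArEF-oxy)phenoxy]-2,6-dimethoxyphenoxy}-2,6-dimethoxy-3-(2,4,6-trimethoxyphenyl)benzaldehyde
Conditions: 26 (1.3 equiv), Cs2CO3, DMSO, 130 °C, argon
Reagents that add atoms: none
Why: Nucleophilic aromatic substitution (SNAr) of a fluorine para to a formyl group, in which both methoxy groups of ring B are meta to the reacting carbon and do not destabilise the Meisenheimer adduct, and the poorly solvated caesium phenoxide in DMSO is reactive enough for the crowded addition step.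

Step 14
Reactants: 27 the aldehyde from step 13
Product: 29 4-{4-[4-methoxy-2,6-bis(ArEF-oxy)phenoxy]-2,6-dimethoxyphenoxy}-2,6-dimethoxy-3-(2,4,6-trimethoxyphenyl)phenol (ring B phenol), via aryl formate 28 (not isolated)
Conditions: mCPBA, CH2Cl2, 0 °C → rt; then K2CO3 (cat.), MeOH, rt, argon
Reagents that add atoms: 3-chloroperbenzoic acid (mCPBA), OOC(=O)c1cccc(Cl)c1
Why: Baeyer–Villiger oxidation and formate methanolysis as in steps 3 and 5, the formyl group again sitting on a ring with two ortho methoxy groups and a para aryloxy group that migrates readily.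

Step 15
Reactants: 29 ring B phenol; 30 1-iodo-3,5-dimethoxybenzene
Product: 31 docosa-O-methyl ether of the target, 2-(3,5-dimethoxyphenoxy)-5-{4-[4-methoxy-2,6-bis(ArEF-oxy)phenoxy]-2,6-dimethoxyphenoxy}-1,3-dimethoxy-4-(2,4,6-trimethoxyphenyl)benzene
Conditions: 30 (2 equiv), CuI (20 mol %), picolinic acid (40 mol %), K3PO4, DMSO, 90 °C, argon
Reagents that add atoms: none
Why: Ullmann-type diaryl ether synthesis with a ligand system known for di-ortho-substituted phenols and unhindered aryl iodides, the oxygen-free conditions with monovalent copper being preferred to an aerobic boronic acid coupling with divalent copper because 29 is an oxidation-prone 2,6-dimethoxyphenol.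

Step 16
Reactants: 31 docosa-O-methyl ether of the target
Product: 32 CNP0117322.0
Conditions: BBr3 (3 equiv per OMe), CH2Cl2, −78 °C → rt; H2O, 0 °C; reversed-phase chromatography under argon
Reagents that add atoms: none
Why: Lewis-acid cleavage of aryl methyl ethers, in which BBr3 binds each methoxy oxygen and bromide removes the methyl group by SN2, while the diaryl ether and biaryl bonds offer no sp3 carbon to attack and stay intact.

**Compound list**
1 | 2,4,6-trimethoxybenzaldehyde | COc1cc(OC)c(C=O)c(OC)c1 | starting material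
2 | 3-bromo-2,4,6-trimethoxybenzaldehyde | COc1cc(OC)c(C=O)c(OC)c1Br | intermediate
3 | 2,4,6-trimethoxyphenylboronic acid | COc1cc(OC)c(B(O)O)c(OC)c1 | starting material
4 | 2,4,6-trimethoxy-3-(2,4,6-trimethoxyphenyl)benzaldehyde | COc1cc(OC)c(-c2c(OC)cc(OC)c(C=O)c2OC)c(OC)c1 | intermediate
5 | 2,4,6-trimethoxy-3-(2,4,6-trimethoxyphenyl)phenyl formate | COc1cc(OC)c(-c2c(OC)cc(OC)c(OC=O)c2OC)c(OC)c1 | intermediate
6 | 2,4,6-trimethoxy-3-(2,4,6-trimethoxyphenyl)phenol (ArEF–OH) | COc1cc(OC)c(-c2c(OC)cc(OC)c(O)c2OC)c(OC)c1 | intermediate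
7 | 2,6-difluoro-4-methoxybenzaldehyde | COc1cc(F)c(C=O)c(F)c1 | starting material
8 | 2-fluoro-4-methoxy-6-(ArEF-oxy)benzaldehyde | COc1cc(F)c(C=O)c(Oc2c(OC)cc(OC)c(-c3c(OC)cc(OC)cc3OC)c2OC)c1 | intermediate
9 | 4-methoxy-2,6-bis(ArEF-oxy)benzaldehyde | COc1cc(Oc2c(OC)cc(OC)c(-c3c(OC)cc(OC)cc3OC)c2OC)c(C=O)c(Oc2c(OC)cc(OC)c(-c3c(OC)cc(OC)cc3OC)c2OC)c1 | intermediate
10 | 4-methoxy-2,6-bis(ArEF-oxy)phenyl formate | COc1cc(Oc2c(OC)cc(OC)c(-c3c(OC)cc(OC)cc3OC)c2OC)c(OC=O)c(Oc2c(OC)cc(OC)c(-c3c(OC)cc(OC)cc3OC)c2OC)c1 | intermediate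
11 | 4-methoxy-2,6-bis(ArEF-oxy)phenol | COc1cc(Oc2c(OC)cc(OC)c(-c3c(OC)cc(OC)cc3OC)c2OC)c(O)c(Oc2c(OC)cc(OC)c(-c3c(OC)cc(OC)cc3OC)c2OC)c1 | intermediate
12 | bromoacetaldehyde diethyl acetal | CCOC(CBr)OCC | starting material
13 | 2-(2,2-diethoxyethoxy)-5-methoxy-1,3-bis(ArEF-oxy)benzene | COc1cc(Oc2c(OC)cc(OC)c(-c3c(OC)cc(OC)cc3OC)c2OC)c(OCC(OCC)OCC)c(Oc2c(OC)cc(OC)c(-c3c(OC)cc(OC)cc3OC)c2OC)c1 | intermediate
14 | 2-[4-methoxy-2,6-bis(ArEF-oxy)phenoxy]acetaldehyde | COc1cc(Oc2c(OC)cc(OC)c(-c3c(OC)cc(OC)cc3OC)c2OC)c(OCC=O)c(Oc2c(OC)cc(OC)c(-c3c(OC)cc(OC)cc3OC)c2OC)c1 | intermediate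
15 | (Z)-3-(dimethylamino)-2-[4-methoxy-2,6-bis(ArEF-oxy)phenoxy]prop-2-enal | COc1cc(Oc2c(OC)cc(OC)c(-c3c(OC)cc(OC)cc3OC)c2OC)c(O/C(C=O)=C\N(C)C)c(Oc2c(OC)cc(OC)c(-c3c(OC)cc(OC)cc3OC)c2OC)c1 | intermediate
16 | 2-[4-methoxy-2,6-bis(ArEF-oxy)phenoxy]malonaldehyde | COc1cc(Oc2c(OC)cc(OC)c(-c3c(OC)cc(OC)cc3OC)c2OC)c(OC(C=O)C=O)c(Oc2c(OC)cc(OC)c(-c3c(OC)cc(OC)cc3OC)c2OC)c1 | intermediate
17 | 1,3-dimethoxypropan-2-one | COCC(=O)COC | starting material
18 | N-methyl-N-{3-(N-methylanilino)-2-[4-methoxy-2,6-bis(ArEF-oxy)phenoxy]prop-2-en-1-ylidene}anilinium chloride | COc1cc(Oc2c(OC)cc(OC)c(-c3c(OC)cc(OC)cc3OC)c2OC)c(O/C(C=[N+](C)c2ccccc2)=C\N(C)c2ccccc2)c(Oc2c(OC)cc(OC)c(-c3c(OC)cc(OC)cc3OC)c2OC)c1.[Cl-] | intermediate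
19 | potassium (Z)-1,3-dimethoxyprop-1-en-2-olate | [K+].[O-]/C(COC)=C\OC | intermediate
20 | (3E,5Z)-1,3-dimethoxy-5-[4-methoxy-2,6-bis(ArEF-oxy)phenoxy]-6-(N-methylanilino)hexa-3,5-dien-2-one | COCC(=O)/C(OC)=C\C(Oc1c(Oc2c(OC)cc(OC)c(-c3c(OC)cc(OC)cc3OC)c2OC)cc(OC)cc1Oc1c(OC)cc(OC)c(-c2c(OC)cc(OC)cc2OC)c1OC)=C\N(C)c1ccccc1 | intermediate
21 | 4-[4-methoxy-2,6-bis(ArEF-oxy)phenoxy]-2,6-dimethoxyphenol | COc1cc(Oc2c(OC)cc(OC)c(-c3c(OC)cc(OC)cc3OC)c2OC)c(Oc2cc(OC)c(O)c(OC)c2)c(Oc2c(OC)cc(OC)c(-c3c(OC)cc(OC)cc3OC)c2OC)c1 | intermediate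
22 | 1-fluoro-3,5-dimethoxybenzene | COc1cc(F)cc(OC)c1 | starting material
23 | (4-fluoro-2,6-dimethoxyphenyl)lithium | [Li]c1c(OC)cc(F)cc1OC | intermediate
24 | 4-fluoro-2,6-dimethoxybenzaldehyde | COc1cc(F)cc(OC)c1C=O | intermediate
25 | 3-bromo-4-fluoro-2,6-dimethoxybenzaldehyde | COc1cc(F)c(Br)c(OC)c1C=O | intermediate
26 | 4-fluoro-2,6-dimethoxy-3-(2,4,6-trimethoxyphenyl)benzaldehyde | COc1cc(OC)c(-c2c(F)cc(OC)c(C=O)c2OC)c(OC)c1 | intermediate
27 | 4-{4-[4-methoxy-2,6-bis(ArEF-oxy)phenoxy]-2,6-dimethoxyphenoxy}-2,6-dimethoxy-3-(2,4,6-trimethoxyphenyl)benzaldehyde | O=Cc1c(OC)cc(Oc2c(OC)cc(Oc3c(Oc4c(OC)cc(OC)c(-c5c(OC)cc(OC)cc5OC)c4OC)cc(OC)cc3Oc3c(OC)cc(OC)c(-c4c(OC)cc(OC)cc4OC)c3OC)cc2OC)c(-c2c(OC)cc(OC)cc2OC)c1OC | intermediate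
28 | formate ester of phenol 29 | O=COc1c(OC)cc(Oc2c(OC)cc(Oc3c(Oc4c(OC)cc(OC)c(-c5c(OC)cc(OC)cc5OC)c4OC)cc(OC)cc3Oc3c(OC)cc(OC)c(-c4c(OC)cc(OC)cc4OC)c3OC)cc2OC)c(-c2c(OC)cc(OC)cc2OC)c1OC | intermediate
29 | 4-{4-[4-methoxy-2,6-bis(ArEF-oxy)phenoxy]-2,6-dimethoxyphenoxy}-2,6-dimethoxy-3-(2,4,6-trimethoxyphenyl)phenol | Oc1c(OC)cc(Oc2c(OC)cc(Oc3c(Oc4c(OC)cc(OC)c(-c5c(OC)cc(OC)cc5OC)c4OC)cc(OC)cc3Oc3c(OC)cc(OC)c(-c4c(OC)cc(OC)cc4OC)c3OC)cc2OC)c(-c2c(OC)cc(OC)cc2OC)c1OC | intermediate
30 | 1-iodo-3,5-dimethoxybenzene | COc1cc(I)cc(OC)c1 | starting material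
31 | docosa-O-methyl ether of the target | COc1cc(OC)cc(Oc2c(OC)cc(Oc3c(OC)cc(Oc4c(Oc5c(OC)cc(OC)c(-c6c(OC)cc(OC)cc6OC)c5OC)cc(OC)cc4Oc4c(OC)cc(OC)c(-c5c(OC)cc(OC)cc5OC)c4OC)cc3OC)c(-c3c(OC)cc(OC)cc3OC)c2OC)c1 | intermediate
32 | CNP0117322.0 | Oc1cc(O)cc(Oc2c(O)cc(Oc3c(O)cc(Oc4c(Oc5c(O)cc(O)c(-c6c(O)cc(O)cc6O)c5O)cc(O)cc4Oc4c(O)cc(O)c(-c5c(O)cc(O)cc5O)c4O)cc3O)c(-c3c(O)cc(O)cc3O)c2O)c1 | target

**Step count**
Total step count: 16. Longest linear sequence: 13 (steps 1–9 and 13–16). Steps 10–12 form the side branch to fragment B–B'.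

**Steps most likely to fail**

Step 9 (labelled step).
- Possible failure: the sequence may stall at the dienaminone stage because the oxidohexatriene closes slowly. Adventitious water may return the salt to the inert enolate of 16. The ketone may be lost to self-aldolisation.
- Fallback: it gives up the ring construction and forms the D–O–C bond on a finished ring by known chemistry.
- It sets out from phenol 11, which is heated with 4-fluoro-2,6-dimethoxybenzaldehyde 24 (Cs2CO3, DMSO, 130 °C). The fluorine of 24 has only hydrogens as neighbours.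
- This SNAr should give 4-[4-methoxy-2,6-bis(ArEF-oxy)phenoxy]-2,6-dimethoxybenzaldehyde F1.
- Baeyer–Villiger oxidation with mCPBA should give 4-[4-methoxy-2,6-bis(ArEF-oxy)phenoxy]-2,6-dimethoxyphenyl formate F2.
- Catalytic K2CO3 in MeOH brings the sequence back to the route at 21.

Step 13.
- Possible failure: the addition step may be too slow, because the two ortho methoxy groups of the phenoxide meet ring B' next to the fluorine. At the temperature then needed, phenoxide-induced demethylation of the methoxy groups ortho to the formyl group can take over.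
- Fallback: it changes the order of bond formation and sets out from 21.
- Compound 21 is treated with the smaller and inductively more activated bromofluoroaldehyde 25 (Cs2CO3, DMSO, 100 °C).
- This should give 3-bromo-4-{4-[4-methoxy-2,6-bis(ArEF-oxy)phenoxy]-2,6-dimethoxyphenoxy}-2,6-dimethoxybenzaldehyde F3.
- Suzuki–Miyaura coupling of this bromide with boronic acid 3 (Pd(OAc)2, SPhos, K3PO4, toluene, 100 °C) then installs ring B' and comes back to the route at 27.

Step 16.
- Possible failure: partly cleaved aryl borates may precipitate from CH2Cl2 before all 22 ethers are cleaved. The free polyphenol may also oxidise in air during aqueous isolation.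
- Fallback: a trap-and-release sequence that sets out from 31.
- After the BBr3 treatment and quench, the crude phenol mixture is acetylated directly (Ac2O, pyridine, DMAP).
- This should give the docosaacetate of the target F4, which can be purified on silica. Fractions that still carry methyl groups are returned to the cleavage.
- Acid-catalysed methanolysis (AcCl cat., MeOH, argon), which avoids phenolate formation, then comes back to the route at 32.

**Further compounds**
F1 | step 9 | 4-[4-methoxy-2,6-bis(ArEF-oxy)phenoxy]-2,6-dimethoxybenzaldehyde | COc1cc(Oc2c(OC)cc(OC)c(-c3c(OC)cc(OC)cc3OC)c2OC)c(Oc2cc(OC)c(C=O)c(OC)c2)c(Oc2c(OC)cc(OC)c(-c3c(OC)cc(OC)cc3OC)c2OC)c1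
F2 | step 9 | 4-[4-methoxy-2,6-bis(ArEF-oxy)phenoxy]-2,6-dimethoxyphenyl formate | COc1cc(Oc2c(OC)cc(OC)c(-c3c(OC)cc(OC)cc3OC)c2OC)c(Oc2cc(OC)c(OC=O)c(OC)c2)c(Oc2c(OC)cc(OC)c(-c3c(OC)cc(OC)cc3OC)c2OC)c1
F3 | step 13 | 3-bromo-4-{4-[4-methoxy-2,6-bis(ArEF-oxy)phenoxy]-2,6-dimethoxyphenoxy}-2,6-dimethoxybenzaldehyde | O=Cc1c(OC)cc(Oc2c(OC)cc(Oc3c(Oc4c(OC)cc(OC)c(-c5c(OC)cc(OC)cc5OC)c4OC)cc(OC)cc3Oc3c(OC)cc(OC)c(-c4c(OC)cc(OC)cc4OC)c3OC)cc2OC)c(Br)c1OC
F4 | step 16 | docosaacetate of the target | CC(=O)Oc1cc(OC(C)=O)cc(Oc2c(OC(C)=O)cc(Oc3c(OC(C)=O)cc(Oc4c(Oc5c(OC(C)=O)cc(OC(C)=O)c(-c6c(OC(C)=O)cc(OC(C)=O)cc6OC(C)=O)c5OC(C)=O)cc(OC(C)=O)cc4Oc4c(OC(C)=O)cc(OC(C)=O)c(-c5c(OC(C)=O)cc(OC(C)=O)cc5OC(C)=O)c4OC(C)=O)cc3OC(C)=O)c(-c3c(OC(C)=O)cc(OC(C)=O)cc3OC(C)=O)c2OC(C)=O)c1
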